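**Plan**
- Retrosynthesis: the bond between C2 of the pyranone ring and C1' of ring B is cut first (Negishi union). Then the pyranone is opened at O1–C2 and C2–C3 (C2 comes from an amide acetal), then the aryl–acetyl bond (Fries), then the ring-A C–O bonds, back to a p-quinone and 2,3-dimethoxyphenol.
- Forward: ring A is fully oxygenated first (Teuber oxidation, Thiele–Winter acetoxylation) and acetylated. Its future 5,6-catechol is tied into a temporary diphenylmethylene ketal ring, which leaves one ortho-OH to close ring C. Ring B is attached afterwards as a benzyl-protected aryl bromide.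
- Enabling feature: the chromone C2–H, an sp2 C–H of the pyranone ring next to ring oxygen O1 and vinylogous to the C4 carbonyl, on a chromone whose ring A carries no C–H. Zincation reverses the native electrophilic polarity of C2 so that it couples with an aryl electrophile.
- The two helpers (ketal ring, benzyl ether) leave together in the final hydrogenolysis.
- Stereochemistry: the target is planar and achiral (no stereocentre, no hindered axis), so nothing has to be set.

Key step: step 7

Assumption: the target has no stereogenic element, so the request for a single enantiomer is met by the achiral compound itself.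

**Step 1**
Reactants: 1 2,3-dimethoxyphenol
Product: 2 2,3-dimethoxy-1,4-benzoquinone
Conditions: (KO3S)2NO (2.2 equiv), aq. KH2PO4, acetone/H2O, 0 °C → rt
Reagents that add atoms: Fremy's salt (dipotassium nitrosodisulfonate), [O]N(S(=O)(=O)[O-])S(=O)(=O)[O-].[K+].[K+]
Why: Teuber oxidation, in which the nitroxyl radical abstracts the phenolic hydrogen, a second equivalent adds at the unsubstituted para carbon and loss of imidodisulfonate gives the p-quinone; the para position of 1 is free, so the 1,4-quinone and not an o-quinone is expected.

**Step 2**
Reactants: 2 2,3-dimethoxy-1,4-benzoquinone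
Product: 3 5,6-dimethoxybenzene-1,2,4-triyl triacetate
Conditions: Ac2O, conc. H2SO4 (cat.), rt → 40 °C; ice-water
Reagents that add atoms: acetic anhydride, CC(=O)OC(C)=O
Why: Thiele–Winter acetoxylation, in which the protonated quinone takes up acetate by 1,4-addition at the unsubstituted C5 (C5 and C6 are equivalent by symmetry; the methoxy-bearing carbons are deactivated as vinylogous esters) and the resulting triol is acetylated in situ, so all five ring oxygens are in place with the two methyl ethers already distinguished from the three future hydroxyls.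

**Step 3**
Reactants: 3 5,6-dimethoxybenzene-1,2,4-triyl triacetate
Product: 4 1-(2,3,6-trihydroxy-4,5-dimethoxyphenyl)ethan-1-one
Conditions: BF3·OEt2, AcOH, 95 °C, N2; then H2O, 95 °C
Reagents that add atoms: none
Why: Fries rearrangement (BF3-mediated C-acetylation) at the only free ring carbon, driven by the stable BF2 chelate of the o-hydroxyaryl ketone; the hot aqueous quench breaks the chelate and hydrolyses the two remaining aryl acetates, and no methoxy group sits ortho to the ketone, so chelation-assisted demethylation is not expected.

**Step 4**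
Reactants: 4 1-(2,3,6-trihydroxy-4,5-dimethoxyphenyl)ethan-1-one
Product: 5 1-(5-hydroxy-6,7-dimethoxy-2,2-diphenyl-1,3-benzodioxol-4-yl)ethan-1-one
Conditions: Ph2CCl2 (1.2 equiv), Ph2O, 175 °C, N2
Reagents that add atoms: dichlorodiphenylmethane, ClC(Cl)(c1ccccc1)c1ccccc1
Why: Catechol ketalisation with a gem-dichloride (two successive SN1-type substitutions through a diaryl-stabilised cation); only the vicinal 2,3-diol can close a five-membered 1,3-benzodioxole, so the temporary ring masks exactly the future 5,6-dihydroxy pair and leaves the 6-OH, hydrogen-bonded to the ketone, as the future pyranone oxygen.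

**Step 5**
Reactants: 5 1-(5-hydroxy-6,7-dimethoxy-2,2-diphenyl-1,3-benzodioxol-4-yl)ethan-1-one
Product: 7 4,5-dimethoxy-2,2-diphenyl-9H-[1,3]dioxolo[4,5-f]chromen-9-one, via enaminone 6 (not isolated)
Conditions: DMF-DMA (3 equiv), toluene, 100 °C; concentrate; then conc. HCl, CH2Cl2, 0 °C → rt
Reagents that add atoms: N,N-dimethylformamide dimethyl acetal, COC(OC)N(C)C
Why: Enaminone route to chromones, in which condensation of the methyl ketone with the amide acetal gives the vinylogous amide and acid then promotes oxa-Michael attack of the single free ortho-hydroxyl and loss of dimethylamine; the ring closure is regiochemically unambiguous and the diaryl ketal should tolerate brief cold acid.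

**Step 6**
Reactants: 8 5-bromo-2-methoxyphenol
Product: 9 2-(benzyloxy)-4-bromo-1-methoxybenzene
Conditions: BnBr, K2CO3, DMF, rt
Reagents that add atoms: benzyl bromide, BrCc1ccccc1
Why: Williamson etherification of the phenoxide with benzyl bromide; benzyl is chosen because it leaves in the same hydrogenolysis as the ketal.

**Step 7**
Reactants: 7 4,5-dimethoxy-2,2-diphenyl-9H-[1,3]dioxolo[4,5-f]chromen-9-one; 9 2-(benzyloxy)-4-bromo-1-methoxybenzene
Product: 11 7-[3-(benzyloxy)-4-methoxyphenyl]-4,5-dimethoxy-2,2-diphenyl-9H-[1,3]dioxolo[4,5-f]chromen-9-one, via C2-zincated chromone 10 (not isolated)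
Conditions: TMPZnCl·LiCl (1.2 equiv), THF, 25 °C; then 9 (1.2 equiv), Pd(OAc)2 (2 mol%), SPhos (4 mol%), THF, 50 °C
Reagents that add atoms: TMPZnCl·LiCl, CC1(C)CCCC(C)(C)N1[Zn]Cl.[Li+].[Cl-] (supplies the ZnCl of 10 only; none of its atoms remains in 11)
Why: The C2–H of the pyranone ring, an sp2 C–H flanked by ring oxygen O1 and vinylogous to the C4 carbonyl, is the most acidic C–H of 7, and the hindered zinc amide removes it to give the stable organozinc 10, which inverts the native electrophilic polarity of C2; Pd(0)/SPhos then effects oxidative addition of bromide 9, Zn-to-Pd transmetalation and reductive elimination to forge the bond between C2 and C1' of ring B. The closest known reaction type is the C2-selective zincation of chromones with TMP–zinc amide bases followed by Negishi arylation to flavones. No ring is closed and no stereocentre is formed. The step needs metalation at C2 and not at C3 or elsewhere: a magnesium-free base is used without added Lewis acid so that no carbonyl-bound base is delivered to C3, ring A of 7 has no C–H at all, and every hydroxyl is masked as ketal, benzyl or methyl ether. The bromide is added only after zincation is complete, so its benzylic hydrogens never meet the base, and the soft C–Zn bond tolerates the carbonyl and the ketal without opening the pyranone ring.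

**Step 8**
Reactants: 11 7-[3-(benzyloxy)-4-methoxyphenyl]-4,5-dimethoxy-2,2-diphenyl-9H-[1,3]dioxolo[4,5-f]chromen-9-one
Product: 12 5,6,3'-trihydroxy-7,8,4'-trimethoxyflavone
Conditions: H2 (1 atm), 10% Pd/C, THF/MeOH, rt
Reagents that add atoms: none
Why: Heterogeneous hydrogenolysis of benzylic C–O bonds, in which the benzyl ether gives toluene and the doubly benzylic ketal carbon gives diphenylmethane, freeing the three hydroxyls in one operation; the aryl methyl ethers are inert and the C2=C3 bond of the flavone, a doubly aryl-conjugated vinylogous ester, is not expected to be reduced at 1 atm and room temperature.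

**Compound list**
1 | 2,3-dimethoxyphenol | COc1cccc(O)c1OC | starting material
2 | 2,3-dimethoxy-1,4-benzoquinone | COC1=C(OC)C(=O)C=CC1=O | intermediate
3 | 5,6-dimethoxybenzene-1,2,4-triyl triacetate | CC(=O)Oc1cc(OC(C)=O)c(OC)c(OC)c1OC(C)=O | intermediate
4 | 1-(2,3,6-trihydroxy-4,5-dimethoxyphenyl)ethan-1-one | CC(=O)c1c(O)c(O)c(OC)c(OC)c1O | intermediate
5 | 1-(5-hydroxy-6,7-dimethoxy-2,2-diphenyl-1,3-benzodioxol-4-yl)ethan-1-one | CC(=O)c1c(O)c(OC)c(OC)c2OC(c3ccccc3)(c3ccccc3)Oc12 | intermediate
6 | (E)-3-(dimethylamino)-1-(5-hydroxy-6,7-dimethoxy-2,2-diphenyl-1,3-benzodioxol-4-yl)prop-2-en-1-one (enaminone) | CN(C)/C=C/C(=O)c1c(O)c(OC)c(OC)c2OC(c3ccccc3)(c3ccccc3)Oc12 | intermediate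
7 | 4,5-dimethoxy-2,2-diphenyl-9H-[1,3]dioxolo[4,5-f]chromen-9-one (7,8-dimethoxychromone with the 5,6-oxygens bridged by CPh2) | O=c1ccoc2c(OC)c(OC)c3OC(c4ccccc4)(c4ccccc4)Oc3c12 | intermediate
8 | 5-bromo-2-methoxyphenol | COc1ccc(Br)cc1O | starting material
9 | 2-(benzyloxy)-4-bromo-1-methoxybenzene | COc1ccc(Br)cc1OCc1ccccc1 | intermediate
10 | chloro(4,5-dimethoxy-9-oxo-2,2-diphenyl-9H-[1,3]dioxolo[4,5-f]chromen-7-yl)zinc (C2-zincated chromone, LiCl adduct) | Cl[Zn]c1cc(=O)c2c(o1)c(OC)c(OC)c1OC(c3ccccc3)(c3ccccc3)Oc12 | intermediate
11 | 7-[3-(benzyloxy)-4-methoxyphenyl]-4,5-dimethoxy-2,2-diphenyl-9H-[1,3]dioxolo[4,5-f]chromen-9-one (3'-O-benzyl-5,6-O-diphenylmethylene derivative of the target) | COc1ccc(-c2cc(=O)c3c(o2)c(OC)c(OC)c2OC(c4ccccc4)(c4ccccc4)Oc23)cc1OCc1ccccc1 | intermediate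
12 | 5,6,3'-trihydroxy-7,8,4'-trimethoxyflavone | COc1ccc(-c2cc(=O)c3c(O)c(O)c(OC)c(OC)c3o2)cc1O | target

**Count and risks**
Total step count: 8. Longest linear sequence: 7 steps (steps 1, 2, 3, 4, 5, 7, 8); step 6 prepares the coupling partner.

Steps most likely to fail:

- Step 7. The zincation may lose regiocontrol, with metalation drifting to C3 if the metal amide is held in the pocket between the C4 carbonyl and the peri ketal oxygen. The organozinc may also be protonated or transmetalate slowly before the electron-rich bromide has undergone oxidative addition. Fallback: setting out from 7, the native electrophilicity of C2 would be used instead of its metalation. Pd(II)-catalysed conjugate addition of commercial 3-(benzyloxy)-4-methoxyphenylboronic acid (Pd(TFA)2, 2,2'-bipyridine, AcOH/THF/H2O, 60 °C) should give the racemic flavanone rac-7-[3-(benzyloxy)-4-methoxyphenyl]-4,5-dimethoxy-2,2-diphenyl-7,8-dihydro-9H-[1,3]dioxolo[4,5-f]chromen-9-one F1. Its C2–C3 bond would then be dehydrogenated (DDQ, dioxane, reflux), which destroys the transient stereocentre and returns to the route at 11.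

- Step 3. Acyl migration to the ring carbon flanked by two oxygens may be incomplete, the acetates may be only partly cleaved, and the hydroquinone-type product may be oxidised by air to an acetylquinone during isolation. Fallback: setting out from 3, the acetyl group would come from a nitrile instead of by acyl migration. Degassed HCl/MeOH should remove the three acetates to give 5,6-dimethoxybenzene-1,2,4-triol F2. Under Houben–Hoesch conditions (MeCN, ZnCl2, HCl gas, Et2O, 0 °C) F2 should be attacked at its only free carbon to give 1-(2,3,6-trihydroxy-4,5-dimethoxyphenyl)ethan-1-iminium chloride F3. Warming F3 in water would hydrolyse it and return to the route at 4.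

- Step 8. Hydrogenolysis of the hindered peri ketal may stall, the C2=C3 bond may be saturated on prolonged exposure, and the chelating product may adsorb on the catalyst or oxidise in air during filtration. Fallback: setting out from 11, the protecting groups would be removed by acid and Lewis acid instead of hydrogen. AcOH/H2O (4:1) at reflux should hydrolyse the ketal to 2-[3-(benzyloxy)-4-methoxyphenyl]-5,6-dihydroxy-7,8-dimethoxy-4H-chromen-4-one F4. BCl3 with pentamethylbenzene (CH2Cl2, −78 °C) should then remove the benzyl group as a cation trapped by the scavenger, leaving the methyl ethers untouched and returning to the route at 12.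

**Further compounds**
F1 | step 7 | rac-7-[3-(benzyloxy)-4-methoxyphenyl]-4,5-dimethoxy-2,2-diphenyl-7,8-dihydro-9H-[1,3]dioxolo[4,5-f]chromen-9-one (racemic flavanone) | COc1ccc(C2CC(=O)c3c(O2)c(OC)c(OC)c2OC(c4ccccc4)(c4ccccc4)Oc23)cc1OCc1ccccc1
F2 | step 3 | 5,6-dimethoxybenzene-1,2,4-triol | Oc1cc(O)c(OC)c(OC)c1O
F3 | step 3 | 1-(2,3,6-trihydroxy-4,5-dimethoxyphenyl)ethan-1-iminium chloride | CC(=[NH2+])c1c(O)c(O)c(OC)c(OC)c1O.[Cl-]
F4 | step 8 | 2-[3-(benzyloxy)-4-methoxyphenyl]-5,6-dihydroxy-7,8-dimethoxy-4H-chromen-4-one | COc1ccc(-c2cc(=O)c3c(O)c(O)c(OC)c(OC)c3o2)cc1OCc1ccccc1
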